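## Retrosynthetic overview

1. Laxiflorin 16 comes from its 4'-O-TBS ether 15 by a last fluoride desilylation.
2. Rings C and A of 15 are closed in one flask from the open-chain triketo-lactone 12. Acid closes ring C (the C2 hydroxyl onto the C8a ketone). Base then closes ring A (C4a onto the butyrolactone carbonyl), which aromatises and frees the 2-hydroxyethyl arm.
3. 12 comes from a Claisen-type union (C8–C8a bond) of the dianion of keto-lactone 10 with dioxinone 6, a masked β-keto acyl donor.
4. 6 comes from a catalytic asymmetric vinylogous Mukaiyama aldol of TBS-vanillin 2 with dienol silane 5, which sets C2. 10 comes from 2-acetylbutyrolactone and prenyl bromide.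
5. Ring order: ring B is bought (vanillin); ring C and then ring A form together in step 6.

Assumption: (R)-Tol-BINAP is written as the ligand antipode that sends the dienolate to the Si face of aldehyde 2 and so gives the (S)-carbinol. This is checked on the first run by Mosher ester analysis of desilylated 6, and the other antipode is used if the sense is opposite. Open-chain intermediates are described with flavanone numbering (O1, C2, C3, C4, C4a, C5–C8, C8a).

## Route

Step 1
Reactants: 1 vanillin
Product: 2 4-(tert-butyldimethylsilyloxy)-3-methoxybenzaldehyde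
Conditions: TBSCl, imidazole, DMF, rt
Reagents that add atoms: tert-butyldimethylsilyl chloride, CC(C)(C)[Si](C)(C)Cl
Why: Standard silyl ether protection of the phenol; the TBS group keeps the phenol from quenching the silyl dienolate in step 3 and blocks a para-phenoxide (quinone methide) racemisation path under base in step 6.

Step 2
Reactants: 3 2,2,6-trimethyl-4H-1,3-dioxin-4-one
Product: 5 2,2-dimethyl-6-methylene-4-(trimethylsilyloxy)-1,3-diox-4-ene, via lithium dioxinone dienolate 4 (not isolated)
Conditions: LDA, THF, −78 °C; then TMSCl, −78 °C to rt; distil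
Reagents that add atoms: trimethylsilyl chloride, C[Si](C)(C)Cl
Why: Kinetic γ-deprotonation of the dioxinone and O-silylation of the vinylogous enolate give the dienol silane (silyl dienolate formation).

Step 3
Reactants: 2 4-(tert-butyldimethylsilyloxy)-3-methoxybenzaldehyde; 5 2,2-dimethyl-6-methylene-4-(trimethylsilyloxy)-1,3-diox-4-ene
Product: 6 (S)-6-{2-[4-(tert-butyldimethylsilyloxy)-3-methoxyphenyl]-2-(trimethylsilyloxy)ethyl}-2,2-dimethyl-4H-1,3-dioxin-4-one
Conditions: 5 (1.5 equiv), Cu(OTf)2 (2 mol %), (R)-Tol-BINAP (2.2 mol %), Bu4N[Ph3SiF2] (4 mol %), THF, −78 °C; non-acidic work-up, Et3N-deactivated silica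
Reagents that add atoms: none
Why: Catalytic enantioselective vinylogous Mukaiyama aldol (copper fluoride/Tol-BINAP dienolate addition): the chiral copper dienolate attacks the Si face of the aldehyde through its γ-carbon, setting the (S)-carbinol that becomes C2, and silyl transfer releases the adduct as its TMS ether.

Step 4
Reactants: 7 2-acetylbutyrolactone (3-acetyloxolan-2-one); 8 prenyl bromide (1-bromo-3-methylbut-2-ene)
Product: 10 3-(5-methylhex-4-enoyl)oxolan-2-one (racemic; labile α-centre), via dilithium acetylbutyrolactone dianion 9 (not isolated)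
Conditions: LDA (2.2 equiv), THF, −78 to 0 °C; then 8, −78 to 0 °C; AcOH
Reagents that add atoms: none
Why: Weiler-type dianion γ-alkylation: the more basic terminal carbanion of the β-keto lactone dianion displaces the allylic bromide (SN2), giving the chain that carries C5–C8, the prenyl group and the masked hydroxyethyl arm.

Step 5
Reactants: 10 3-(5-methylhex-4-enoyl)oxolan-2-one (3 equiv); 6 (S)-dioxinone TMS ether
Product: 12 3-[(7S)-7-[4-(tert-butyldimethylsilyloxy)-3-methoxyphenyl]-2-(3-methylbut-2-enyl)-3,5-dioxo-7-(trimethylsilyloxy)heptanoyl]oxolan-2-one (keto/enol tautomers; epimers at the two labile methine carbons), via dilithium ketolactone dianion 11 (not isolated)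
Conditions: 10, LDA (6 equiv), THF, −78 to 0 °C; then 6 (1 equiv), −78 to −30 °C; AcOH, pH 7 buffer; used crude
Reagents that add atoms: none
Why: Proposed new method: the terminal (γ) carbanion of dianion 11 adds to the dioxinone carbonyl of 6 (a vinylogous carbonate with no free OH), and the tetrahedral intermediate collapses with loss of acetone to a stabilised β-diketonate, which drives this Claisen-type acylation and forms the C8–C8a bond; the closest known reaction types are the Huckin–Weiler acylation of β-keto ester dianions with esters and the alkoxide ring-opening of dioxinones to β-keto esters; the C2 centre is not touched.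

Step 6
Reactants: 12 open-chain triketo-lactone TMS ether
Product: 15 (2S)-2-[4-(tert-butyldimethylsilyloxy)-3-methoxyphenyl]-5,7-dihydroxy-6-(2-hydroxyethyl)-8-(3-methylbut-2-enyl)-2,3-dihydro-4H-chromen-4-one, via hydroxy triketone 13 (not isolated), via dihydropyranone 14 (not isolated)
Conditions: TsOH·H2O (0.2 equiv), MeCN, 0 °C to rt; then DBU (4 equiv), rt; AcOH
Reagents that add atoms: none
Why: Proposed new method: acid removes the TMS group and the freed C2 hydroxyl adds to the C8a ketone, the hemiketal dehydrating to the vinylogous ester 14 (ring C; the C2–O bond is never broken, so the (S) centre is retained), then DBU forms the cross-conjugated dienolate whose C4a attacks the lactone carbonyl in a 6-exo Dieckmann-type (Claisen) closure, the ring alkoxide leaves as the 2-hydroxyethyl arm and tautomerisation gives the phloroglucinol ring A irreversibly; the closest known reaction types are the acid cyclodehydration of δ-hydroxy-β-diketones to 2,3-dihydro-4H-pyran-4-ones and the biomimetic Claisen cyclisation of triketo esters to acylphloroglucinols.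

Step 7
Reactants: 15 4'-O-TBS laxiflorin
Product: 16 laxiflorin, (2S)-5,7-dihydroxy-2-(4-hydroxy-3-methoxyphenyl)-6-(2-hydroxyethyl)-8-(3-methylbut-2-enyl)-2,3-dihydro-4H-chromen-4-one
Conditions: KHF2, MeOH, rt
Reagents that add atoms: none
Why: Fluoride desilylation of the aryl silyl ether under near-neutral, slightly acidic conditions, which leaves the base-sensitive C2 centre, the prenyl group and the free phenols untouched.

## Compound list

1 | vanillin (4-hydroxy-3-methoxybenzaldehyde) | COc1cc(C=O)ccc1O | starting material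
2 | 4-(tert-butyldimethylsilyloxy)-3-methoxybenzaldehyde | COc1cc(C=O)ccc1O[Si](C)(C)C(C)(C)C | intermediate
3 | 2,2,6-trimethyl-4H-1,3-dioxin-4-one | CC1=CC(=O)OC(C)(C)O1 | starting material
4 | lithium 2,2-dimethyl-6-methylene-1,3-diox-4-en-4-olate (lithium dienolate of 3) | [Li+].C=C1C=C([O-])OC(C)(C)O1 | intermediate
5 | 2,2-dimethyl-6-methylene-4-(trimethylsilyloxy)-1,3-diox-4-ene | C=C1C=C(O[Si](C)(C)C)OC(C)(C)O1 | intermediate
6 | (S)-6-{2-[4-(tert-butyldimethylsilyloxy)-3-methoxyphenyl]-2-(trimethylsilyloxy)ethyl}-2,2-dimethyl-4H-1,3-dioxin-4-one | COc1cc([C@@H](O[Si](C)(C)C)CC2=CC(=O)OC(C)(C)O2)ccc1O[Si](C)(C)C(C)(C)C | intermediate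
7 | 2-acetylbutyrolactone (3-acetyloxolan-2-one, racemic) | CC(=O)C1CCOC1=O | starting material
8 | prenyl bromide (1-bromo-3-methylbut-2-ene) | CC(C)=CCBr | starting material
9 | dilithium dianion of 7 (dienediolate) | [Li+].[Li+].C=C([O-])C1=C([O-])OCC1 | intermediate
10 | 3-(5-methylhex-4-enoyl)oxolan-2-one (racemic, labile α-centre) | CC(C)=CCCC(=O)C1CCOC1=O | intermediate
11 | dilithium dianion of 10 (dienediolate) | [Li+].[Li+].CC(C)=CCC=C([O-])C1=C([O-])OCC1 | intermediate
12 | 3-[(7S)-7-[4-(tert-butyldimethylsilyloxy)-3-methoxyphenyl]-2-(3-methylbut-2-enyl)-3,5-dioxo-7-(trimethylsilyloxy)heptanoyl]oxolan-2-one (epimers at the two labile methine carbons) | COc1cc([C@@H](O[Si](C)(C)C)CC(=O)CC(=O)C(CC=C(C)C)C(=O)C2CCOC2=O)ccc1O[Si](C)(C)C(C)(C)C | intermediate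
13 | 3-[(7S)-7-[4-(tert-butyldimethylsilyloxy)-3-methoxyphenyl]-7-hydroxy-2-(3-methylbut-2-enyl)-3,5-dioxoheptanoyl]oxolan-2-one | COc1cc([C@@H](O)CC(=O)CC(=O)C(CC=C(C)C)C(=O)C2CCOC2=O)ccc1O[Si](C)(C)C(C)(C)C | intermediate
14 | (2S)-2-[4-(tert-butyldimethylsilyloxy)-3-methoxyphenyl]-6-[5-methyl-1-oxo-1-(2-oxooxolan-3-yl)hex-4-en-2-yl]-2,3-dihydro-4H-pyran-4-one | COc1cc([C@@H]2CC(=O)C=C(C(CC=C(C)C)C(=O)C3CCOC3=O)O2)ccc1O[Si](C)(C)C(C)(C)C | intermediate
15 | (2S)-2-[4-(tert-butyldimethylsilyloxy)-3-methoxyphenyl]-5,7-dihydroxy-6-(2-hydroxyethyl)-8-(3-methylbut-2-enyl)-2,3-dihydro-4H-chromen-4-one | COc1cc([C@@H]2CC(=O)c3c(O)c(CCO)c(O)c(CC=C(C)C)c3O2)ccc1O[Si](C)(C)C(C)(C)C | intermediate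
16 | laxiflorin, (2S)-5,7-dihydroxy-2-(4-hydroxy-3-methoxyphenyl)-6-(2-hydroxyethyl)-8-(3-methylbut-2-enyl)-2,3-dihydro-4H-chromen-4-one | COc1cc([C@@H]2CC(=O)c3c(O)c(CCO)c(O)c(CC=C(C)C)c3O2)ccc1O | target

## Step count and risks

Total steps: 7. Longest linear sequence: 5 (steps 1, 3, 5, 6, 7 from vanillin).

Most likely to fail, first: step 6. The acid stage could give a γ-pyrone from the 1,3,5-triketone instead of 14, the enolisable lactone may be a sluggish acyl acceptor, and DBU could erode the ee by reversible ring-C opening. The fallback closes ring A through a neutral acylketene instead of an anionic lactone Dieckmann. It sets out from 6, with 8 and commercial tert-butyl acetoacetate. LDA dianion prenylation of tert-butyl acetoacetate with 8 gives tert-butyl 7-methyl-3-oxooct-6-enoate F1. C-alkylation with NaH and (2-iodoethoxy)(tert-butyl)dimethylsilane gives tert-butyl 2-[2-(tert-butyldimethylsilyloxy)ethyl]-7-methyl-3-oxooct-6-enoate F2. The dianion of F2 is acylated by 6 as in step 5 to give the open-chain triketo ester F3. Catalytic TsOH·H2O closes ring C to the dihydropyranone F4. Heating F4 in toluene at 110 °C expels tert-butanol to give the acylketene F5, whose enol form is a dienylketene that undergoes 6π-electrocyclisation and tautomerisation to bis-TBS laxiflorin F6 with no base present. HF·pyridine in THF removes both silyl groups, and the route is rejoined at 16.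

Second: step 5. The dianion may deprotonate 6 at its γ-CH2 instead of adding to the carbonyl, or the siloxy group may be eliminated. The fallback is a neutral thermal union through an acylketene instead of a carbanion Claisen. It sets out from 10 and 6. Compound 10 is converted (TMSCl/Et3N, then LDA/TMSCl) into its bis(trimethylsilyl) dienol ether, 2-(trimethylsilyloxy)-3-[5-methyl-1-(trimethylsilyloxy)hexa-1,4-dien-1-yl]-4,5-dihydrofuran F7. Heating 6 with F7 in toluene at 110 °C releases acetone and the acylketene F8, which is C-acylated by the terminal carbon of F7. A pH 7 aqueous work-up hydrolyses the silyl enol ethers, and the route is rejoined at 12.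

Third: step 3. The electron-rich aldehyde may give low conversion or ee, and the ligand sense is assumed. The fallback sets the carbinol by asymmetric ketone reduction instead of asymmetric C–C bond formation. It sets out from 2 and 3. The lithium dienolate 4 adds to 2 at −78 °C to give the racemic hydroxy dioxinone F9. Dess–Martin oxidation gives the keto dioxinone F10. Noyori transfer hydrogenation with RuCl[(S,S)-TsDPEN](p-cymene) in HCO2H/Et3N gives the (S)-hydroxy dioxinone F11. TMSCl/imidazole silylates it, and the route is rejoined at 6.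

## Further compounds

F1 | step 6 | tert-butyl 7-methyl-3-oxooct-6-enoate | CC(C)=CCCC(=O)CC(=O)OC(C)(C)C
F2 | step 6 | tert-butyl 2-[2-(tert-butyldimethylsilyloxy)ethyl]-7-methyl-3-oxooct-6-enoate | CC(C)=CCCC(=O)C(CCO[Si](C)(C)C(C)(C)C)C(=O)OC(C)(C)C
F3 | step 6 | tert-butyl (9S)-9-[4-(tert-butyldimethylsilyloxy)-3-methoxyphenyl]-2-[2-(tert-butyldimethylsilyloxy)ethyl]-4-(3-methylbut-2-enyl)-3,5,7-trioxo-9-(trimethylsilyloxy)nonanoate | COc1cc([C@@H](O[Si](C)(C)C)CC(=O)CC(=O)C(CC=C(C)C)C(=O)C(CCO[Si](C)(C)C(C)(C)C)C(=O)OC(C)(C)C)ccc1O[Si](C)(C)C(C)(C)C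
F4 | step 6 | tert-butyl 2-[2-(tert-butyldimethylsilyloxy)ethyl]-4-{(2S)-2-[4-(tert-butyldimethylsilyloxy)-3-methoxyphenyl]-4-oxo-3,4-dihydro-2H-pyran-6-yl}-7-methyl-3-oxooct-6-enoate | COc1cc([C@@H]2CC(=O)C=C(C(CC=C(C)C)C(=O)C(CCO[Si](C)(C)C(C)(C)C)C(=O)OC(C)(C)C)O2)ccc1O[Si](C)(C)C(C)(C)C
F5 | step 6 | acylketene from F4, 2-[2-(tert-butyldimethylsilyloxy)ethyl]-4-{(2S)-2-[4-(tert-butyldimethylsilyloxy)-3-methoxyphenyl]-4-oxo-3,4-dihydro-2H-pyran-6-yl}-7-methylocta-1,6-diene-1,3-dione | COc1cc([C@@H]2CC(=O)C=C(C(CC=C(C)C)C(=O)C(CCO[Si](C)(C)C(C)(C)C)=C=O)O2)ccc1O[Si](C)(C)C(C)(C)C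
F6 | step 6 | (2S)-2-[4-(tert-butyldimethylsilyloxy)-3-methoxyphenyl]-6-[2-(tert-butyldimethylsilyloxy)ethyl]-5,7-dihydroxy-8-(3-methylbut-2-enyl)-2,3-dihydro-4H-chromen-4-one | COc1cc([C@@H]2CC(=O)c3c(O)c(CCO[Si](C)(C)C(C)(C)C)c(O)c(CC=C(C)C)c3O2)ccc1O[Si](C)(C)C(C)(C)C
F7 | step 5 | 2-(trimethylsilyloxy)-3-[5-methyl-1-(trimethylsilyloxy)hexa-1,4-dien-1-yl]-4,5-dihydrofuran | CC(C)=CCC=C(O[Si](C)(C)C)C1=C(O[Si](C)(C)C)OCC1
F8 | step 5 | (5S)-5-[4-(tert-butyldimethylsilyloxy)-3-methoxyphenyl]-5-(trimethylsilyloxy)pent-1-ene-1,3-dione (acylketene from 6) | COc1cc([C@@H](O[Si](C)(C)C)CC(=O)C=C=O)ccc1O[Si](C)(C)C(C)(C)C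
F9 | step 3 | racemic 6-{2-[4-(tert-butyldimethylsilyloxy)-3-methoxyphenyl]-2-hydroxyethyl}-2,2-dimethyl-4H-1,3-dioxin-4-one | COc1cc(C(O)CC2=CC(=O)OC(C)(C)O2)ccc1O[Si](C)(C)C(C)(C)C
F10 | step 3 | 6-{2-[4-(tert-butyldimethylsilyloxy)-3-methoxyphenyl]-2-oxoethyl}-2,2-dimethyl-4H-1,3-dioxin-4-one | COc1cc(C(=O)CC2=CC(=O)OC(C)(C)O2)ccc1O[Si](C)(C)C(C)(C)C
F11 | step 3 | (S)-6-{2-[4-(tert-butyldimethylsilyloxy)-3-methoxyphenyl]-2-hydroxyethyl}-2,2-dimethyl-4H-1,3-dioxin-4-one | COc1cc([C@@H](O)CC2=CC(=O)OC(C)(C)O2)ccc1O[Si](C)(C)C(C)(C)C
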